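## Structural features

The target is a naphthazarin, a 5,8-dihydroxy-1,4-naphthoquinone in which a quinone ring (C1–C4, C4a, C8a) is fused to a dihydroxybenzene ring (C4a–C8a), and C2 of the quinone ring is bonded directly to C1' of a cyclobutane. In that four-membered ring C1' is a fully substituted carbinol carbon (bonded to C2, the ester oxygen, C2' and C4'), C2' is the neighbouring gem-dimethyl carbon, and C3' and C4' are methylenes, so two quaternary carbons stand side by side in a strained ring. C1' is the only stereocentre (R) and has no stereogenic neighbour, so the stereochemical task is absolute configuration at a tertiary oxygen-bearing carbon; the only other stereo-element is the Z double bond of the angelate, (2Z)-2-methylbut-2-enoate, on the C1' oxygen. The angelate isomerises to the tiglate under nucleophilic catalysis, radical or acid conditions; the tertiary C1'–O bond can ionise with ring expansion or elimination; and the naphthazarin is redox-active, acidic and base-sensitive, so it should appear last. The real difficulty is the C1'–C2' bond between the two quaternary carbons, together with acylation of the heavily shielded C1' hydroxyl without loss of alkene geometry. The key step uses the fact that C1' (oxygen and aryl) and C2' (two methyls) map onto the oxygenated carbon of an aryl silyl enol ether and the disubstituted carbon of dimethylketene, with C4' as the enol ether methylene and C3' as the ketene carbonyl carbon. The carbonyl left at C3' is bonded directly to the gem-dimethyl carbon C2' and stands 1,3 to C1'; it is a hindered, neopentyl-type ketone, not one remote from both quaternary centres, and this governs its reduction and deoxygenation.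

## Logic of the disconnections

**18 to 14 and 16.** The C4a–C5 and C8–C8a bonds of 18 are cut, removing the whole dihydroxybenzene ring as the four-carbon unit 16 and leaving 14. The cut is made here because 16 carries both phenolic oxygens at the correct oxidation level, so no phenol protecting group is ever needed and the sensitive naphthazarin is formed in the last step. The forward step must take the unsubstituted C=C of 14 in preference to the substituted one and must leave the enoate alone. 16 goes back to 15 by cutting two O–Si bonds.

**14 to 13.** The two quinone C=O groups are traced back to two aryl–OCH3 groups. The dimethoxyarene of 13 is inert to every earlier step and supplies the cation stabilisation needed in the key step. The forward oxidation has to spare the enoate and must not ionise the tertiary C1'–O bond.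

**13 to 9 and 10.** The acyl C–O bond of the ester is cut. The acyl group is introduced late because its Z alkene would not survive the stannyl-radical, hydride and fluoride steps before it. The demand is heavy: acyl transfer to a tertiary oxygen flanked by a quaternary carbon and an ortho-substituted aryl group, without Z-to-E isomerisation; this is met by using the alkoxide 12 and the symmetrical anhydride 11.

**9 to 8, 7 and 6.** First the O–Si bond is restored, then the C3'–H bond is traced back to a C3'–O bond. These are changes of functional group only; the oxygen at C3' is what remains of the ring-forming step. The forward sequence needs a radical at C3' that is reduced faster than the ring opens, and a silyl ether that stays in place until that radical chemistry is over.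

**6 to 5.** The carbinol C3'–H bond is traced back to the ketone. This one reduction both prepares the deoxygenation and separates the enantiomers of 5, because a catalyst-controlled hydride transfer converts them into diastereomers. The demand is reagent control strong enough to override the remote C1' centre, and a hydroxyl that ends up trans to the siloxy group so that no silyl migration can follow.

**5 to 2 and 4.** The C1'–C2' and C3'–C4' bonds are cut together. This removes the ring, both skeletal bonds and the quaternary–quaternary junction in one operation and leads to two flat, achiral partners. The forward step must close a four-membered ring between two fully substituted carbons faster than silyl transfer or dimerisation of 4 can intervene. For this reason 2 keeps its bulky silyl group and 4 is generated slowly in the presence of 2, with a chelating ether to hold back the zinc salt.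

**4 to 3, and 2 to 1.** 4 is traced to 3 by restoring two C–Br bonds, and 2 to 1 by cutting the O–Si bond. Both are one-step preparations from commercial materials; the only demand is that 4 is never accumulated.

## Other disconnections considered

**Alternative 1:** The cut is the C1–C2 bond of the quinone ring (with the C3–H bond). It leads back to the alkynyl hydroxybenzocyclobutenone A2, which would come from addition of the lithium acetylide of the silylated alkynol A3 to the symmetrical dione A4; A3 in turn needs 2,2-dimethylcyclobutan-1-one A5. In the forward key step, heating A2 would open the four-membered ring by a 4π-electrocyclic process to an ortho-quinoid ketene, whose ketene carbon would bond to the far alkyne carbon; transfer of the hydroxyl hydrogen to C3 would then give the naphthoquinone A1.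
- In its favour: the position of the side chain on the quinone ring is fixed by connectivity, A4 is symmetrical so mono-addition has no regiochemical issue, and the plan is convergent. Only an sp2–sp2 bond is formed, whereas the chosen key step must force a quaternary–quaternary bond; on intrinsic bond-forming difficulty Alternative 1 is the better plan. It also brings in the cyclobutane without a surplus carbonyl, so it needs no deoxygenation, and here too it is the better.
- Against it: A3 requires either an enantioselective alkynylation of the hindered ketone A5 or the resolution of a tertiary propargylic alcohol, both less tractable than resolving through a secondary carbinol. A4 is a multi-step building block. A1 still carries two aryl methyl ethers peri to the quinone carbonyls, whose cleavage normally calls for strong Lewis acid or further oxidation, which a tertiary cyclobutyl ester and an angelate would not be expected to tolerate. Desilylation and acylation would have to be carried out on a quinone, where an alkoxide is a liability.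
- Comparison: on stereocontrol the two plans are equal in that neither key step sets C1'. On step count Alternative 1 would be similar or longer once A3 and A4 are included, and its endgame is clearly the weaker.

**Alternative 2:** The cut is at C4–C4a and C1–C8a. In the forward key step the aryne released by fluoride from the silyl triflate A8 would add across the 2,5-positions of the furyl cyclobutyl angelate A7 to give the 1,4-epoxide A6 as both bridgehead epimers.
- In its favour: the conditions are mild and near neutral, the angelate is already in place on a simple carbinol before any quinone exists, and two C–C bonds form in one convergent step. On mildness and on step count up to the carbon skeleton this alternative is the better.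
- Against it: A6 is still far from the target. The oxa-bridge has to be opened to a naphthol with acid, next to an ionisable tertiary ester; the naphthol must be oxidised to the quinone; and two methyl ethers must again be cleaved. A7 requires the same hindered tertiary acylation as step 7 of the chosen plan (equal on that point), and the resolution of a tertiary furyl carbinol made from A5.
- Comparison: the key steps are equal with respect to C1', since both are stereochemically silent there. Mechanistically the aryne cycloaddition is the simpler and probably the more dependable single step. The chosen plan is better after the key step, because it reaches the naphthazarin without any ether cleavage.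

**Alternative 3:** The cuts are C3–C4, C1–C2 and C1–C8a. In the forward key step the aryl(methoxy)carbene complex A10, (CO)5Cr=C(OMe)Ar with zerovalent chromium, would react with the alkyne A3 by alkyne insertion, CO insertion and electrocyclic closure to give the 4-methoxy-1-naphthol A9.
- In its favour: regiochemistry is predictable, with the bulky alkyne substituent ending ortho to the new phenol. The para-methoxyphenol of A9 should be oxidised directly to the quinone by (NH4)2Ce(NO3)6. The methoxymethyl ethers come off under mild acid, so the unveiling of the naphthazarin would be easier than in Alternatives 1 and 2 and roughly equal to the chosen plan.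
- Against it: chromium carbonyl chemistry is used stoichiometrically, with toxic metal waste. The alkyne carries a quaternary propargylic carbon flanked by a second quaternary carbon, which may divert the vinylcarbene and vinylketene intermediates into cyclobutenone or furan formation. A10 takes several steps from the aryllithium. Enantioenriched A3 is needed as in Alternative 1, and the acid used for acetal removal would meet the tertiary ester.
- Comparison: stereochemically equal (C1' is not set in the key step). Mechanistically it has more branch points than the polar [2+2]. In step count it would be comparable or longer.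

In all three alternatives the cyclobutane with its vicinal quaternary carbons is brought in ready-made through A5. Forming the C1' carbinol by nucleophilic addition to a ketone is simpler than the ring closure of the chosen plan, and this is a genuine advantage of the alternatives. The price is the resolution of a tertiary alcohol and a harder endgame.

Key step: step 2

Remark on the chemistry: the 5,8-dihydroxy-1,4-naphthoquinone core is a pair of rapidly interconverting tautomers, so the form with the side chain on the quinonoid ring and the form with it on the benzenoid ring are treated as one compound, 18.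

## Route

Step 1
Reactants: 1 2',5'-dimethoxyacetophenone
Product: 2 tert-butyl{[1-(2,5-dimethoxyphenyl)ethenyl]oxy}dimethylsilane
Conditions: t-BuMe2SiOSO2CF3 (1.2 equiv), Et3N (1.5 equiv), CH2Cl2, 0 → 20 °C
Reagents that add atoms: tert-butyldimethylsilyl trifluoromethanesulfonate, CC(C)(C)[Si](C)(C)OS(=O)(=O)C(F)(F)F
Why: Soft enolisation of an aryl methyl ketone by silyl triflate and amine (O-silylation); the methyl group is the only enolisable site, so a single silyl enol ether should result and no stereocentre is involved.

Step 2
Reactants: 2 tert-butyl{[1-(2,5-dimethoxyphenyl)ethenyl]oxy}dimethylsilane; 3 2-bromo-2-methylpropanoyl bromide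
Product: 5 3-[(tert-butyldimethylsilyl)oxy]-3-(2,5-dimethoxyphenyl)-2,2-dimethylcyclobutan-1-one (racemate), via dimethylketene 4 (not isolated)
Conditions: Zn (activated, 3 equiv), 3 (2.5 equiv) added over 6 h to 2, Et2O–MeOCH2CH2OMe (4:1), 25 → 35 °C
Reagents that add atoms: none
Why: Zn debrominates 3 to dimethylketene 4, which is consumed as it forms by the electron-rich alkene of 2 in a ketene–enol ether [2+2] cycloaddition, the known route from ketenes and alkyl or silyl enol ethers to 3-alkoxy- and 3-siloxycyclobutanones. The process is strongly asynchronous: the methylene carbon of 2 (future C4') attacks the sp carbon of the ketene (future C3') in the plane of the C=O π* orbital, giving a zwitterion made of an aryl- and siloxy-stabilised cation at C1' and an enolate whose carbon terminus is C2'. The four-membered ring then closes by C-alkylation of that enolate on the oxocarbenium carbon, a 4-(enolendo)-exo-trig closure that forms the C1'–C2' bond between two fully substituted carbons inside the ion pair. Regiochemistry (ketone at C3', next to C2' and 1,3 to C1') follows from this polarity. C1' becomes a stereocentre, but nothing in either achiral partner distinguishes its faces, so 5 should form as the racemate and the configuration is selected in step 3. The selectivities actually needed are chemoselectivities: cross-addition over ketene dimerisation, secured by slow generation of 4 in the presence of all of 2, and ring closure over O-to-O silyl transfer or Lewis-acid reopening of the donor–acceptor cyclobutane, secured by the bulky tert-butyldimethylsilyl group and by 1,2-dimethoxyethane, which ties up ZnBr2.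

Step 3
Reactants: 5 3-[(tert-butyldimethylsilyl)oxy]-3-(2,5-dimethoxyphenyl)-2,2-dimethylcyclobutan-1-one (racemate)
Product: 6 (1R,3R)-3-[(tert-butyldimethylsilyl)oxy]-3-(2,5-dimethoxyphenyl)-2,2-dimethylcyclobutan-1-ol (hydroxyl trans to the siloxy group)
Conditions: NADPH-dependent ketoreductase (R-selective at the carbonyl carbon, chosen from an enzyme panel), NADP+ (cat.), i-PrOH, KH2PO4/K2HPO4 buffer pH 7.0, Me2SO (10 vol%), 30 °C; separation of the two diastereomeric alcohols on SiO2
Reagents that add atoms: none
Why: Enzymatic ketone reduction under catalyst control: hydride from NADPH should go to the same carbonyl face in both enantiomers because the enzyme distinguishes the CMe2 flank from the CH2 flank, so the enantiomers of 5 become diastereomeric alcohols (a divergent reaction on a racemate) and 6, from (3S)-5, is separated by chromatography. The new carbinol centre (R) is set by the enzyme and serves only as a handle, with the enzyme chosen so that the hydroxyl of 6 is trans to the siloxy group; the assignment would rest on NOE contacts and Mosher-ester analysis of the carbinol.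

Step 4
Reactants: 6 (1R,3R)-3-[(tert-butyldimethylsilyl)oxy]-3-(2,5-dimethoxyphenyl)-2,2-dimethylcyclobutan-1-ol
Product: 7 O-[(1R,3R)-3-[(tert-butyldimethylsilyl)oxy]-3-(2,5-dimethoxyphenyl)-2,2-dimethylcyclobutyl] S-methyl carbonodithioate
Conditions: NaH, THF, 0 °C; CS2; then MeI, 0 → 20 °C
Reagents that add atoms: carbon disulfide, S=C=S; iodomethane, CI
Why: Xanthate formation, the first stage of a Barton–McCombie deoxygenation: the small sodium alkoxide adds to CS2 even at this neopentyl-type position and the dithiocarbonate is S-methylated; the trans arrangement of O–Na and O–Si excludes 1,3 O-to-O silyl migration.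

Step 5
Reactants: 7 O-[(1R,3R)-3-[(tert-butyldimethylsilyl)oxy]-3-(2,5-dimethoxyphenyl)-2,2-dimethylcyclobutyl] S-methyl carbonodithioate
Product: 8 tert-butyl{[(1R)-1-(2,5-dimethoxyphenyl)-2,2-dimethylcyclobutyl]oxy}dimethylsilane
Conditions: Bu3SnH (3 equiv, 0.3 M), azobisisobutyronitrile (0.2 equiv, in portions), toluene, 90 °C
Reagents that add atoms: none
Why: Barton–McCombie radical deoxygenation: Bu3Sn• adds to C=S, fragmentation releases the secondary C3' radical, and this takes hydrogen from Bu3SnH; the high stannane concentration should make hydrogen transfer outrun ring-opening β-scission, which is also stereoelectronically disfavoured in a cyclobutyl radical. The auxiliary C3' centre is erased and C1' is not touched.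

Step 6
Reactants: 8 tert-butyl{[(1R)-1-(2,5-dimethoxyphenyl)-2,2-dimethylcyclobutyl]oxy}dimethylsilane
Product: 9 (1R)-1-(2,5-dimethoxyphenyl)-2,2-dimethylcyclobutan-1-ol
Conditions: Bu4NF (3 equiv), THF, 50 °C
Reagents that add atoms: none
Why: Fluoride-induced Si–O cleavage driven by the Si–F bond; the basic medium avoids ionisation of the tertiary benzylic C–O bond, and with the ketone gone no retro-aldol opening is possible.

Step 7
Reactants: 9 (1R)-1-(2,5-dimethoxyphenyl)-2,2-dimethylcyclobutan-1-ol; 10 angelic acid, (2Z)-2-methylbut-2-enoic acid
Product: 13 (1R)-1-(2,5-dimethoxyphenyl)-2,2-dimethylcyclobutyl (2Z)-2-methylbut-2-enoate, via angelic anhydride 11 (not isolated), via lithium alkoxide 12 (not isolated)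
Conditions: 10 (2.4 equiv), N,N'-dicyclohexylcarbodiimide (1.2 equiv), CH2Cl2, 0 → 20 °C, filter, concentrate; 9, LiN(SiMe3)2 (1.1 equiv), THF, −78 °C; then 11, −78 → 0 °C
Reagents that add atoms: none
Why: Carbodiimide dehydration of 10 to its symmetrical anhydride, then acylation of a lithium tert-alkoxide, which is far more nucleophilic than the shielded neutral alcohol. No nucleophilic amine catalyst is present, so the conjugate addition–elimination path that turns angelates into tiglates is closed; the C1'–O bond is not broken, so the configuration is kept.

Step 8
Reactants: 13 (1R)-1-(2,5-dimethoxyphenyl)-2,2-dimethylcyclobutyl (2Z)-2-methylbut-2-enoate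
Product: 14 (1R)-1-(3,6-dioxocyclohexa-1,4-dien-1-yl)-2,2-dimethylcyclobutyl (2Z)-2-methylbut-2-enoate
Conditions: (NH4)2Ce(NO3)6 (2.5 equiv), MeCN–H2O (2:1), 0 °C, 15 min
Reagents that add atoms: water, O
Why: Oxidative demethylation of a hydroquinone dimethyl ether by two equivalents of tetravalent cerium through the arene radical cation, with water attacking the methoxy-bearing carbons and methanol leaving. The electron-poor trisubstituted enoate and the benzylic carbon, which has no hydrogen, should not be oxidised, and the short cold reaction limits acid contact with the tertiary ester.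

Step 9
Reactants: 15 succinic anhydride
Product: 16 2,5-bis(trimethylsiloxy)furan
Conditions: Me3SiCl (2.5 equiv), Et3N (2.5 equiv), ZnCl2 (cat.), MeCN, 25 → 60 °C; distillation under reduced pressure
Reagents that add atoms: chlorotrimethylsilane, C[Si](C)(C)Cl
Why: Twofold O-silylation of the anhydride through its enol forms, a known preparation of this furan; the product is moisture-sensitive and is used directly.

Step 10
Reactants: 14 (1R)-1-(3,6-dioxocyclohexa-1,4-dien-1-yl)-2,2-dimethylcyclobutyl (2Z)-2-methylbut-2-enoate; 16 2,5-bis(trimethylsiloxy)furan
Product: 18 (1R)-1-(5,8-dihydroxy-1,4-dioxo-1,4-dihydronaphthalen-2-yl)-2,2-dimethylcyclobutyl (2Z)-2-methylbut-2-enoate, via oxa-bridged cycloadduct 17 (not isolated)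
Conditions: 16 (1.3 equiv), CH2Cl2, −30 → 20 °C; then SiO2 or dilute aqueous HCl work-up
Reagents that add atoms: none
Why: Diels–Alder reaction of the electron-rich bis(siloxy)furan with the quinone at its unsubstituted C=C (the other is shielded by the quaternary C1' substituent), the known furan route from benzoquinones to naphthazarins. The doubly ketal-like oxygen bridge of 17 should collapse with loss of hexamethyldisiloxane to a 4a,8a-dihydro tetraone that enolises to the naphthazarin, so no oxidant is needed and C1' is not involved.

## Compound list

1 | 2',5'-dimethoxyacetophenone, 1-(2,5-dimethoxyphenyl)ethan-1-one | CC(=O)c1cc(OC)ccc1OC | starting material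
2 | tert-butyl{[1-(2,5-dimethoxyphenyl)ethenyl]oxy}dimethylsilane | C=C(O[Si](C)(C)C(C)(C)C)c1cc(OC)ccc1OC | intermediate
3 | 2-bromo-2-methylpropanoyl bromide | CC(C)(Br)C(=O)Br | starting material
4 | dimethylketene, 2-methylprop-1-en-1-one | CC(C)=C=O | intermediate (not isolated)
5 | 3-[(tert-butyldimethylsilyl)oxy]-3-(2,5-dimethoxyphenyl)-2,2-dimethylcyclobutan-1-one, racemate; the (3S)-enantiomer that is carried on is drawn | CC(C)(C)[Si](C)(C)O[C@]1(c2cc(OC)ccc2OC)CC(=O)C1(C)C | intermediate
6 | (1R,3R)-3-[(tert-butyldimethylsilyl)oxy]-3-(2,5-dimethoxyphenyl)-2,2-dimethylcyclobutan-1-ol | CC(C)(C)[Si](C)(C)O[C@]1(c2cc(OC)ccc2OC)C[C@@H](O)C1(C)C | intermediate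
7 | O-[(1R,3R)-3-[(tert-butyldimethylsilyl)oxy]-3-(2,5-dimethoxyphenyl)-2,2-dimethylcyclobutyl] S-methyl carbonodithioate | CC(C)(C)[Si](C)(C)O[C@]1(c2cc(OC)ccc2OC)C[C@@H](OC(=S)SC)C1(C)C | intermediate
8 | tert-butyl{[(1R)-1-(2,5-dimethoxyphenyl)-2,2-dimethylcyclobutyl]oxy}dimethylsilane | CC(C)(C)[Si](C)(C)O[C@]1(c2cc(OC)ccc2OC)CCC1(C)C | intermediate
9 | (1R)-1-(2,5-dimethoxyphenyl)-2,2-dimethylcyclobutan-1-ol | O[C@]1(c2cc(OC)ccc2OC)CCC1(C)C | intermediate
10 | angelic acid, (2Z)-2-methylbut-2-enoic acid | C/C=C(/C)C(=O)O | starting material
11 | angelic anhydride, (2Z)-2-methylbut-2-enoic anhydride | C/C=C(/C)C(=O)OC(=O)/C(C)=C\C | intermediate (not isolated)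
12 | lithium (1R)-1-(2,5-dimethoxyphenyl)-2,2-dimethylcyclobutan-1-olate | [Li+].[O-][C@]1(c2cc(OC)ccc2OC)CCC1(C)C | intermediate (not isolated)
13 | (1R)-1-(2,5-dimethoxyphenyl)-2,2-dimethylcyclobutyl (2Z)-2-methylbut-2-enoate | C/C=C(/C)C(=O)O[C@]1(c2cc(OC)ccc2OC)CCC1(C)C | intermediate
14 | (1R)-1-(3,6-dioxocyclohexa-1,4-dien-1-yl)-2,2-dimethylcyclobutyl (2Z)-2-methylbut-2-enoate | C/C=C(/C)C(=O)O[C@]1(C2=CC(=O)C=CC2=O)CCC1(C)C | intermediate
15 | succinic anhydride | O=C1CCC(=O)O1 | starting material
16 | 2,5-bis(trimethylsiloxy)furan | C[Si](C)(C)Oc1ccc(O[Si](C)(C)C)o1 | intermediate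
17 | (1R)-1-[1,4-dioxo-5,8-bis(trimethylsiloxy)-1,4,4a,5,8,8a-hexahydro-5,8-epoxynaphthalen-2-yl]-2,2-dimethylcyclobutyl (2Z)-2-methylbut-2-enoate, mixture of diastereomers at the new ring carbons | C/C=C(/C)C(=O)O[C@]1(C2=CC(=O)C3C(C2=O)C2(O[Si](C)(C)C)C=CC3(O[Si](C)(C)C)O2)CCC1(C)C | intermediate (not isolated)
18 | (1R)-1-(5,8-dihydroxy-1,4-dioxo-1,4-dihydronaphthalen-2-yl)-2,2-dimethylcyclobutyl (2Z)-2-methylbut-2-enoate | C/C=C(/C)C(=O)O[C@]1(C2=CC(=O)c3c(O)ccc(O)c3C2=O)CCC1(C)C | target

## Step count and least certain steps

Total step count: 10. Longest linear sequence: 9 steps (steps 1 to 8 and step 10; step 9 is a one-step branch).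

**Step 2 (key step).** The most likely failure is that the zwitterion does not close between the two fully substituted carbons and instead collapses by silyl or proton transfer to an open-chain acylation product. Dimerisation of 4, direct acylation of 2 by 3, and zinc-salt-induced reopening of the donor–acceptor cyclobutane are further losses. A first remedy at the level of conditions is to distil 4 from the zinc debromination and combine it salt-free with 2 in MeCN. The fallback sets out from 2 and comes back at 5: N,N-dimethylisobutyramide is converted with (CF3SO2)2O and 2,4,6-collidine in CH2Cl2 into tetramethylketeniminium triflate F1, a far stronger electrophile than 4 that cannot dimerise. Its [2+2] cycloaddition with 2 should give cyclobutaniminium triflate F2, and mild hydrolysis with aqueous NaHCO3 would deliver 5.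

**Step 7.** Acyl transfer to the heavily shielded alkoxide may stall. Prolonged exposure of the ester to base may also cause γ-deprotonation with loss of the Z geometry. The fallback sets out from 9 and comes back at 13, building the alkene after the ester: 9 is esterified with 2-[bis(2,2,2-trifluoroethoxy)phosphoryl]propanoic acid and N,N'-dicyclohexylcarbodiimide, a pairing that acylates hindered alcohols through a phosphonoketene, to give phosphonate ester F6. Still–Gennari olefination of F6 with acetaldehyde (KN(SiMe3)2, 18-crown-6, THF, −78 °C) should then form the trisubstituted Z-enoate.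

**Step 3.** The bulky, α-quaternary cyclobutanone may be accepted poorly by the enzyme, or catalyst control may be incomplete for one enantiomer, which would erode the enantiomeric purity of the separated alcohol. If only a cis-selective enzyme is found, the alkoxide-free thioacylation described below applies. The fallback sets out from 5 and comes back at 8: the enantiomers of 5 are separated by preparative chromatography on a chiral stationary phase, and the (3S)-ketone is reduced with NaBH4 to 6, to its carbinol epimer (1S,3R)-alcohol F3, or to both. 6 continues through steps 4 and 5. F3, in which hydroxyl and siloxy groups are cis, is thioacylated without forming an alkoxide (PhOC(S)Cl, pyridine, 4-dimethylaminopyridine) to O-phenyl thionocarbonate F4, which is reduced under the conditions of step 5 to 8.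

**Step 5.** Ring-opening β-scission of the C3' radical toward a benzylic, siloxy-stabilised radical may compete with hydrogen transfer, and addition of the stannyl radical to the hindered thiocarbonyl may be slow. The fallback sets out from 6 and comes back at 8 without a stannyl-radical chain: oxidation of 6 (Dess–Martin periodinane, NaHCO3) returns the ketone as the single (3S)-enantiomer of 5, and condensation with 4-methylbenzenesulfonohydrazide gives tosylhydrazone F5. Reduction of F5 with catecholborane followed by NaOAc·3H2O delivers the first hydrogen by polar hydride addition to C=N and the second on loss of sulfinate and dinitrogen from the monoalkyldiazene.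

**Step 10.** The very electron-rich, moisture-sensitive 16 may be consumed by electron transfer to the quinone or by Mukaiyama–Michael addition instead of cycloaddition. The fallback sets out from 14 and comes back at 18 by an Alder–Rickert sequence. 1,4-Bis(trimethylsiloxy)cyclohexa-1,3-diene F7 (from cyclohexane-1,4-dione, Me3SiCl, Et3N), a less oxidisable diene, should add to the unsubstituted C=C of 14 to give bicyclo[2.2.2]octene adduct F8. Enolisation (Et3N) and oxidation (Ag2O) would give ethano-bridged quinone F9, which on heating in toluene should extrude ethene to 5,8-bis(trimethylsiloxy)naphthoquinone F10. Mild acid desilylation (dilute HCl, THF) then gives 18.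

## Further compounds

F1 | step 2 | N-methyl-N-(2-methylprop-1-en-1-ylidene)methanaminium trifluoromethanesulfonate (tetramethylketeniminium triflate) | CC(C)=C=[N+](C)C.[O-]S(=O)(=O)C(F)(F)F
F2 | step 2 | N-{3-[(tert-butyldimethylsilyl)oxy]-3-(2,5-dimethoxyphenyl)-2,2-dimethylcyclobutylidene}-N-methylmethanaminium trifluoromethanesulfonate, racemate; the enantiomer leading to 6 is drawn | CC(C)(C)[Si](C)(C)O[C@]1(c2cc(OC)ccc2OC)CC(=[N+](C)C)C1(C)C.[O-]S(=O)(=O)C(F)(F)F
F3 | step 3 | (1S,3R)-3-[(tert-butyldimethylsilyl)oxy]-3-(2,5-dimethoxyphenyl)-2,2-dimethylcyclobutan-1-ol | CC(C)(C)[Si](C)(C)O[C@]1(c2cc(OC)ccc2OC)C[C@H](O)C1(C)C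
F4 | step 3 | O-[(1S,3R)-3-[(tert-butyldimethylsilyl)oxy]-3-(2,5-dimethoxyphenyl)-2,2-dimethylcyclobutyl] O-phenyl carbonothioate | CC(C)(C)[Si](C)(C)O[C@]1(c2cc(OC)ccc2OC)C[C@H](OC(=S)Oc2ccccc2)C1(C)C
F5 | step 5 | N'-{(3R)-3-[(tert-butyldimethylsilyl)oxy]-3-(2,5-dimethoxyphenyl)-2,2-dimethylcyclobutylidene}-4-methylbenzenesulfonohydrazide, C=N geometry not fixed | CC(C)(C)[Si](C)(C)O[C@]1(c2cc(OC)ccc2OC)CC(=NNS(=O)(=O)c2ccc(C)cc2)C1(C)C
F6 | step 7 | (1R)-1-(2,5-dimethoxyphenyl)-2,2-dimethylcyclobutyl 2-[bis(2,2,2-trifluoroethoxy)phosphoryl]propanoate, both epimers at the phosphonate-bearing carbon | CC(C(=O)O[C@]1(c2cc(OC)ccc2OC)CCC1(C)C)P(=O)(OCC(F)(F)F)OCC(F)(F)F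
F7 | step 10 | 1,4-bis(trimethylsiloxy)cyclohexa-1,3-diene | C[Si](C)(C)OC1=CC=C(O[Si](C)(C)C)CC1
F8 | step 10 | (1R)-1-[1,4-dioxo-5,8-bis(trimethylsiloxy)-1,4,4a,5,8,8a-hexahydro-5,8-ethanonaphthalen-2-yl]-2,2-dimethylcyclobutyl (2Z)-2-methylbut-2-enoate, mixture of diastereomers at the new ring carbons | C/C=C(/C)C(=O)O[C@]1(C2=CC(=O)C3C(C2=O)C2(O[Si](C)(C)C)C=CC3(O[Si](C)(C)C)CC2)CCC1(C)C
F9 | step 10 | (1R)-1-[1,4-dioxo-5,8-bis(trimethylsiloxy)-1,4,5,8-tetrahydro-5,8-ethanonaphthalen-2-yl]-2,2-dimethylcyclobutyl (2Z)-2-methylbut-2-enoate | C/C=C(/C)C(=O)O[C@]1(C2=CC(=O)C3=C(C2=O)C2(O[Si](C)(C)C)C=CC3(O[Si](C)(C)C)CC2)CCC1(C)C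
F10 | step 10 | (1R)-1-[1,4-dioxo-5,8-bis(trimethylsiloxy)-1,4-dihydronaphthalen-2-yl]-2,2-dimethylcyclobutyl (2Z)-2-methylbut-2-enoate | C/C=C(/C)C(=O)O[C@]1(C2=CC(=O)c3c(O[Si](C)(C)C)ccc(O[Si](C)(C)C)c3C2=O)CCC1(C)C
A1 | alternative 1 | (1R)-1-(5,8-dimethoxy-1,4-dioxo-1,4-dihydronaphthalen-2-yl)-2,2-dimethylcyclobutyl triethylsilyl ether | CC[Si](CC)(CC)O[C@]1(C2=CC(=O)c3c(OC)ccc(OC)c3C2=O)CCC1(C)C
A2 | alternative 1 | 8-hydroxy-2,5-dimethoxy-8-{[(1R)-2,2-dimethyl-1-(triethylsiloxy)cyclobutyl]ethynyl}bicyclo[4.2.0]octa-1,3,5-trien-7-one, both epimers at the carbinol carbon | CC[Si](CC)(CC)O[C@]1(C#CC2(O)C(=O)c3c(OC)ccc(OC)c32)CCC1(C)C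
A3 | alternative 1 | triethyl{[(1R)-1-ethynyl-2,2-dimethylcyclobutyl]oxy}silane | CC[Si](CC)(CC)O[C@]1(C#C)CCC1(C)C
A4 | alternative 1 | 2,5-dimethoxybicyclo[4.2.0]octa-1,3,5-triene-7,8-dione (3,6-dimethoxybenzocyclobutenedione) | COc1ccc(OC)c2c1C(=O)C2=O
A5 | alternative 1 | 2,2-dimethylcyclobutan-1-one | CC1(C)CCC1=O
A6 | alternative 2 | (1R)-1-(5,8-dimethoxy-1,4-dihydro-1,4-epoxynaphthalen-2-yl)-2,2-dimethylcyclobutyl (2Z)-2-methylbut-2-enoate, both bridgehead epimers | C/C=C(/C)C(=O)O[C@]1(C2=CC3OC2c2c(OC)ccc(OC)c23)CCC1(C)C
A7 | alternative 2 | (1R)-1-(furan-3-yl)-2,2-dimethylcyclobutyl (2Z)-2-methylbut-2-enoate | C/C=C(/C)C(=O)O[C@]1(c2ccoc2)CCC1(C)C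
A8 | alternative 2 | 3,6-dimethoxy-2-(trimethylsilyl)phenyl trifluoromethanesulfonate | COc1ccc(OC)c([Si](C)(C)C)c1OS(=O)(=O)C(F)(F)F
A9 | alternative 3 | 2-[(1R)-2,2-dimethyl-1-(triethylsiloxy)cyclobutyl]-4-methoxy-5,8-bis(methoxymethoxy)naphthalen-1-ol | CC[Si](CC)(CC)O[C@]1(c2cc(OC)c3c(OCOC)ccc(OCOC)c3c2O)CCC1(C)C
A10 | alternative 3 | pentacarbonyl{[2,5-bis(methoxymethoxy)phenyl](methoxy)methylidene}chromium, (CO)5Cr=C(OMe)Ar, zerovalent chromium | COC(=[Cr])c1cc(OCOC)ccc1OCOC.[C-]#[O+].[C-]#[O+].[C-]#[O+].[C-]#[O+].[C-]#[O+]
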